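**Strategy**

Everything rests on cutting the pyran (ring C) at the aryl ether bond C8a–O1. C3 is configurationally labile only as the α-carbon of the C4 ketone, and O1 sits on A-ring carbon C8a, ortho to C4a, which carries C4; the ring is therefore closed while C4 is still a silyl-protected carbinol. One Pd-catalysed intramolecular O-arylation joins the primary C2 hydroxyl to C8a, building the chroman without touching C3. Its precursor is an open-chain 2,3-diaryl-3-silyloxypropan-1-ol bearing bromine at the future C8a, made by an auxiliary-controlled syn-aldol that fixes C3 as S; C4 is erased later by neutral oxidation.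

Key step: step 12

Remark on stereochemistry: when a syn-aldol chain is closed into the pyran, the C3 aryl and the C4 oxygen end up trans. With the (R)-auxiliary the ring-closure substrate is therefore (2S,3R) and its product the (3S,4R)-trans isoflavan. Only C3 has to be right, because C4 becomes the ketone.

Remark on protecting groups: the C4 oxygen carries TIPS, because this bulky group resists 1,3 O→O silyl migration to the primary alkoxide during hydride reduction and during the carbonate-mediated ring closure.

Remark on starting materials: tributyl(3-methylbut-2-en-1-yl)stannane 4 and methyl 2-(2,4-dihydroxyphenyl)acetate 6 are taken as commercial. Abbreviations: prenyl = 3-methylbut-2-en-1-yl, MOM = methoxymethyl, TIPS = triisopropylsilyl.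

**Route**

Step 1
Reactants: 1 2-bromo-4-hydroxybenzaldehyde
Product: 2 2-bromo-4-hydroxy-5-iodobenzaldehyde
Conditions: NIS (1.0 equiv), TsOH·H2O (10 mol%), MeCN, 0 °C → rt, dark
Reagents that add atoms: N-iodosuccinimide, O=C1CCC(=O)N1I
Why: Electrophilic aromatic iodination ortho to the phenol should occur at C5, which is unhindered and para to bromine, and not at C3, which lies between Br and OH; one equivalent of NIS limits di-iodination.

Step 2
Reactants: 2 2-bromo-4-hydroxy-5-iodobenzaldehyde
Product: 3 2-bromo-5-iodo-4-(methoxymethoxy)benzaldehyde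
Conditions: MOMCl (1.5 equiv), iPr2NEt (2 equiv), CH2Cl2, 0 °C → rt
Reagents that add atoms: chloromethyl methyl ether, COCCl
Why: O-Alkylation of the acidic phenol with the chloromethyl ether under amine base (MOM acetal formation) is routine and leaves the aldehyde and both halides untouched.

Step 3
Reactants: 3 2-bromo-5-iodo-4-(methoxymethoxy)benzaldehyde; 4 tributyl(3-methylbut-2-en-1-yl)stannane
Product: 5 2-bromo-4-(methoxymethoxy)-5-(3-methylbut-2-en-1-yl)benzaldehyde
Conditions: Pd(PPh3)4 (5 mol%), DMF, 80 °C
Reagents that add atoms: none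
Why: Stille cross-coupling, in which Pd(0) inserts into the C–I bond much faster than into the C–Br bond and the prenyl group is delivered through its CH2 terminus because reductive elimination occurs at the less hindered allyl carbon; aldehyde and MOM ether are inert under these neutral conditions.

Step 4
Reactants: 6 methyl 2-(2,4-dihydroxyphenyl)acetate
Product: 7 methyl 2-[2,4-bis(methoxymethoxy)phenyl]acetate
Conditions: MOMCl (3 equiv), iPr2NEt (4 equiv), CH2Cl2, 0 °C → 40 °C
Reagents that add atoms: chloromethyl methyl ether, COCCl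
Why: Double O-alkylation of both phenols (MOM acetal formation) under mild amine base, to which the methyl ester is stable.

Step 5
Reactants: 7 methyl 2-[2,4-bis(methoxymethoxy)phenyl]acetate
Product: 8 methyl 2-[5-iodo-2,4-bis(methoxymethoxy)phenyl]acetate
Conditions: NIS (1.05 equiv), MeCN, 0 °C → rt, dark
Reagents that add atoms: N-iodosuccinimide, O=C1CCC(=O)N1I
Why: Electrophilic aromatic iodination at C5, para to the 2-OMOM and ortho to the 4-OMOM group, is favoured over C3, which lies between two OMOM groups, and the acid-free medium preserves the acetals.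

Step 6
Reactants: 8 methyl 2-[5-iodo-2,4-bis(methoxymethoxy)phenyl]acetate; 4 tributyl(3-methylbut-2-en-1-yl)stannane
Product: 9 methyl 2-[2,4-bis(methoxymethoxy)-5-(3-methylbut-2-en-1-yl)phenyl]acetate
Conditions: Pd(PPh3)4 (5 mol%), DMF, 90 °C
Reagents that add atoms: none
Why: Stille cross-coupling of the aryl iodide with the allylic stannane, as in step 3, should install the linear prenyl group while the ester and MOM ethers stay intact under neutral conditions.

Step 7
Reactants: 9 methyl 2-[2,4-bis(methoxymethoxy)-5-(3-methylbut-2-en-1-yl)phenyl]acetate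
Product: 10 2-[2,4-bis(methoxymethoxy)-5-(3-methylbut-2-en-1-yl)phenyl]acetic acid
Conditions: LiOH·H2O (3 equiv), THF/MeOH/H2O (3:1:1), rt; then 1 M HCl to pH 4, 0 °C
Reagents that add atoms: lithium hydroxide, [Li+].[OH-]
Why: Saponification (BAc2 ester hydrolysis) is compatible with MOM ethers and the prenyl group, and brief cold acidification to pH 4 frees the acid without acetal loss.

Step 8
Reactants: 10 2-[2,4-bis(methoxymethoxy)-5-(3-methylbut-2-en-1-yl)phenyl]acetic acid; 11 (R)-4-benzyl-2-oxazolidinone
Product: 13 (R)-4-benzyl-3-{2-[2,4-bis(methoxymethoxy)-5-(3-methylbut-2-en-1-yl)phenyl]acetyl}oxazolidin-2-one, via mixed pivalic anhydride 12 (not isolated)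
Conditions: PivCl (1.1 equiv), Et3N (2.5 equiv), THF, −20 °C; then LiCl (1.1 equiv), 11 (1.0 equiv), −20 °C → rt
Reagents that add atoms: none
Why: N-Acylation of the oxazolidinone through the mixed pivalic anhydride (LiCl/Et3N activation of the carbamate N–H) occurs at the unhindered arylacetyl carbonyl and avoids acid chlorides that could endanger the MOM ethers.

Step 9
Reactants: 13 (R)-4-benzyl-3-{2-[2,4-bis(methoxymethoxy)-5-(3-methylbut-2-en-1-yl)phenyl]acetyl}oxazolidin-2-one; 5 2-bromo-4-(methoxymethoxy)-5-(3-methylbut-2-en-1-yl)benzaldehyde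
Product: 16 (R)-4-benzyl-3-{(2R,3R)-3-[2-bromo-4-(methoxymethoxy)-5-prenylphenyl]-2-[2,4-bis(methoxymethoxy)-5-prenylphenyl]-3-hydroxypropanoyl}oxazolidin-2-one, via dibutylboron Z-enolate 14 (not isolated), via dibutylboron aldolate 15 (not isolated)
Conditions: Bu2BOTf (1.2 equiv), iPr2NEt (1.4 equiv), CH2Cl2, −78 → 0 °C; 5 (1.1 equiv), −78 → 0 °C; then pH 7 buffer, MeOH, 30% H2O2, 0 °C
Reagents that add atoms: none
Why: Evans boron syn-aldol, in which soft enolisation gives the Z(O)-enolate and this adds to the aldehyde through a chair-like six-membered boron transition state with the auxiliary carbonyl turned away from the enolate oxygen, so that the aldehyde meets the enolate face opposite the benzyl group; this should set C2 (R, the future C3 of the target) and the carbinol C3 (R) together in the syn sense.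

Step 10
Reactants: 16 (R)-4-benzyl-3-{(2R,3R)-3-[2-bromo-4-(methoxymethoxy)-5-prenylphenyl]-2-[2,4-bis(methoxymethoxy)-5-prenylphenyl]-3-hydroxypropanoyl}oxazolidin-2-one
Product: 17 (R)-4-benzyl-3-{(2R,3R)-3-[2-bromo-4-(methoxymethoxy)-5-prenylphenyl]-2-[2,4-bis(methoxymethoxy)-5-prenylphenyl]-3-[(triisopropylsilyl)oxy]propanoyl}oxazolidin-2-one
Conditions: TIPSOTf (1.5 equiv), 2,6-lutidine (3 equiv), CH2Cl2, 0 °C → rt
Reagents that add atoms: triisopropylsilyl trifluoromethanesulfonate, CC(C)[Si](OS(=O)(=O)C(F)(F)F)(C(C)C)C(C)C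
Why: Silylation of the secondary carbinol with a silyl triflate and a hindered pyridine base is not basic enough to start a retro-aldol, and the bulky TIPS ether blocks later retro-aldol cleavage and silyl migration.

Step 11
Reactants: 17 (R)-4-benzyl-3-{(2R,3R)-3-[2-bromo-4-(methoxymethoxy)-5-prenylphenyl]-2-[2,4-bis(methoxymethoxy)-5-prenylphenyl]-3-[(triisopropylsilyl)oxy]propanoyl}oxazolidin-2-one
Product: 18 (2S,3R)-3-[2-bromo-4-(methoxymethoxy)-5-prenylphenyl]-2-[2,4-bis(methoxymethoxy)-5-prenylphenyl]-3-[(triisopropylsilyl)oxy]propan-1-ol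
Conditions: LiBH4 (3 equiv), H2O (3 equiv), Et2O/THF, 0 °C → rt
Reagents that add atoms: none
Why: Reductive cleavage of the N-acyloxazolidinone by lithium borohydride at the lithium-activated exocyclic carbonyl should give the primary alcohol and release the auxiliary, without enolisation at C2 and without touching the aryl bromide, MOM or silyl ethers (the descriptor at C2 changes from R to S only because the priority of C1 falls).

Step 12
Reactants: 18 (2S,3R)-3-[2-bromo-4-(methoxymethoxy)-5-prenylphenyl]-2-[2,4-bis(methoxymethoxy)-5-prenylphenyl]-3-[(triisopropylsilyl)oxy]propan-1-ol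
Product: 19 (3S,4R)-trans-7,2',4'-tris(methoxymethoxy)-6,5'-diprenyl-4-[(triisopropylsilyl)oxy]isoflavan
Conditions: Pd(OAc)2 (5 mol%), 2-(di-tert-butylphosphino)-1,1'-binaphthyl (6 mol%), Cs2CO3 (1.5 equiv), toluene, 75 °C
Reagents that add atoms: none
Why: Pd(0) carrying the bulky di-tert-butyl biaryl phosphine inserts into the C8a–Br bond, the primary C2 hydroxyl binds palladium and is deprotonated by Cs2CO3, and C–O reductive elimination from the resulting seven-membered arylpalladium alkoxide forms C8a–O1. The closest known reaction type is the Buchwald–Hartwig intramolecular etherification of aryl bromides with primary alcohols to give chromans. The pyran is closed as a six-membered ring by bonding of the tethered oxygen to the aryl carbon (6-exo-type closure through the oxapalladacycle). No stereocentre is created: C3 and C4 come unchanged from the aldol, and C3–H is not acidic because C4 is a silyl ether, so the carbonate can neither epimerise C3 nor trigger retro-aldol cleavage. The step needs O-arylation to outrun β-hydride elimination and needs a single nucleophile; the bulky electron-rich ligand accelerates reductive elimination, the primary hydroxyl is the only free OH, and the TIPS ether neither migrates nor binds palladium.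

Step 13
Reactants: 19 (3S,4R)-trans-7,2',4'-tris(methoxymethoxy)-6,5'-diprenyl-4-[(triisopropylsilyl)oxy]isoflavan
Product: 20 (3S,4R)-trans-7,2',4'-tris(methoxymethoxy)-6,5'-diprenylisoflavan-4-ol
Conditions: TBAF (1 M in THF, 3 equiv), THF, rt → 45 °C
Reagents that add atoms: none
Why: Fluoride-mediated desilylation is driven by the strong Si–F bond, and with C4 still a carbinol C3–H is not acidic, so basic fluoride cannot epimerise C3; MOM ethers and prenyl groups are inert.

Step 14
Reactants: 20 (3S,4R)-trans-7,2',4'-tris(methoxymethoxy)-6,5'-diprenylisoflavan-4-ol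
Product: 21 (3S)-7,2',4'-tris(methoxymethoxy)-6,5'-diprenylisoflavan-4-one
Conditions: Dess–Martin periodinane (1.5 equiv), NaHCO3 (5 equiv), CH2Cl2, 0 °C → rt; cold, brief Na2S2O3/NaHCO3 work-up
Reagents that add atoms: none
Why: Dess–Martin oxidation of the benzylic secondary alcohol proceeds by ligand exchange at iodine and intramolecular proton removal under bicarbonate-buffered, essentially neutral conditions, so the now acidic C3–H meets neither base nor strong acid and the S configuration should be kept while the C4 stereocentre is removed.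

Step 15
Reactants: 21 (3S)-7,2',4'-tris(methoxymethoxy)-6,5'-diprenylisoflavan-4-one
Product: 22 (3S)-7,2',4'-trihydroxy-6,5'-diprenylisoflavan-4-one (CNP0166009.1)
Conditions: HCl (1.25 M in MeOH, 10 equiv), MeOH/THF, 0 °C → rt, stopped at full conversion
Reagents that add atoms: none
Why: Acid-catalysed acetal methanolysis of the three aryl MOM ethers (each lost as dimethoxymethane) should proceed in dilute methanolic HCl at or below room temperature, conditions chosen to stay below those that cyclise o-prenylphenols to chromans and to keep acid-mediated enolisation of the C4 ketone slow.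

**Compound list**

1 | 2-bromo-4-hydroxybenzaldehyde | O=Cc1ccc(O)cc1Br | starting material
2 | 2-bromo-4-hydroxy-5-iodobenzaldehyde | O=Cc1cc(I)c(O)cc1Br | intermediate
3 | 2-bromo-5-iodo-4-(methoxymethoxy)benzaldehyde | COCOc1cc(Br)c(C=O)cc1I | intermediate
4 | tributyl(3-methylbut-2-en-1-yl)stannane | CCCC[Sn](CCCC)(CCCC)CC=C(C)C | starting material
5 | 2-bromo-4-(methoxymethoxy)-5-(3-methylbut-2-en-1-yl)benzaldehyde | COCOc1cc(Br)c(C=O)cc1CC=C(C)C | intermediate
6 | methyl 2-(2,4-dihydroxyphenyl)acetate | COC(=O)Cc1ccc(O)cc1O | starting material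
7 | methyl 2-[2,4-bis(methoxymethoxy)phenyl]acetate | COC(=O)Cc1ccc(OCOC)cc1OCOC | intermediate
8 | methyl 2-[5-iodo-2,4-bis(methoxymethoxy)phenyl]acetate | COC(=O)Cc1cc(I)c(OCOC)cc1OCOC | intermediate
9 | methyl 2-[2,4-bis(methoxymethoxy)-5-(3-methylbut-2-en-1-yl)phenyl]acetate | COC(=O)Cc1cc(CC=C(C)C)c(OCOC)cc1OCOC | intermediate
10 | 2-[2,4-bis(methoxymethoxy)-5-(3-methylbut-2-en-1-yl)phenyl]acetic acid | OC(=O)Cc1cc(CC=C(C)C)c(OCOC)cc1OCOC | intermediate
11 | (R)-4-benzyl-2-oxazolidinone | O=C1N[C@H](Cc2ccccc2)CO1 | starting material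
12 | mixed anhydride of acid 10 with pivalic acid | CC(C)(C)C(=O)OC(=O)Cc1cc(CC=C(C)C)c(OCOC)cc1OCOC | intermediate
13 | (R)-4-benzyl-3-{2-[2,4-bis(methoxymethoxy)-5-(3-methylbut-2-en-1-yl)phenyl]acetyl}oxazolidin-2-one | O=C(Cc1cc(CC=C(C)C)c(OCOC)cc1OCOC)N1[C@H](Cc2ccccc2)COC1=O | intermediate
14 | dibutylboron (Z)-enolate of imide 13 | CCCCB(CCCC)O/C(=C\c1cc(CC=C(C)C)c(OCOC)cc1OCOC)N1[C@H](Cc2ccccc2)COC1=O | intermediate
15 | O-dibutylboryl aldolate of 16, (2R,3R) | CC(C)=CCc1cc([C@H](OB(CCCC)CCCC)[C@H](C(=O)N2[C@H](Cc3ccccc3)COC2=O)c2cc(CC=C(C)C)c(OCOC)cc2OCOC)c(Br)cc1OCOC | intermediate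
16 | (R)-4-benzyl-3-{(2R,3R)-3-[2-bromo-4-(methoxymethoxy)-5-prenylphenyl]-2-[2,4-bis(methoxymethoxy)-5-prenylphenyl]-3-hydroxypropanoyl}oxazolidin-2-one | CC(C)=CCc1cc([C@H](O)[C@H](C(=O)N2[C@H](Cc3ccccc3)COC2=O)c2cc(CC=C(C)C)c(OCOC)cc2OCOC)c(Br)cc1OCOC | intermediate
17 | (R)-4-benzyl-3-{(2R,3R)-3-[2-bromo-4-(methoxymethoxy)-5-prenylphenyl]-2-[2,4-bis(methoxymethoxy)-5-prenylphenyl]-3-[(triisopropylsilyl)oxy]propanoyl}oxazolidin-2-one | CC(C)=CCc1cc([C@H](O[Si](C(C)C)(C(C)C)C(C)C)[C@H](C(=O)N2[C@H](Cc3ccccc3)COC2=O)c2cc(CC=C(C)C)c(OCOC)cc2OCOC)c(Br)cc1OCOC | intermediate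
18 | (2S,3R)-3-[2-bromo-4-(methoxymethoxy)-5-prenylphenyl]-2-[2,4-bis(methoxymethoxy)-5-prenylphenyl]-3-[(triisopropylsilyl)oxy]propan-1-ol | CC(C)=CCc1cc([C@H](O[Si](C(C)C)(C(C)C)C(C)C)[C@H](CO)c2cc(CC=C(C)C)c(OCOC)cc2OCOC)c(Br)cc1OCOC | intermediate
19 | (3S,4R)-trans-7,2',4'-tris(methoxymethoxy)-6,5'-diprenyl-4-[(triisopropylsilyl)oxy]isoflavan | CC(C)=CCc1cc2c(cc1OCOC)OC[C@H](c1cc(CC=C(C)C)c(OCOC)cc1OCOC)[C@H]2O[Si](C(C)C)(C(C)C)C(C)C | intermediate
20 | (3S,4R)-trans-7,2',4'-tris(methoxymethoxy)-6,5'-diprenylisoflavan-4-ol | CC(C)=CCc1cc2c(cc1OCOC)OC[C@H](c1cc(CC=C(C)C)c(OCOC)cc1OCOC)[C@H]2O | intermediate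
21 | (3S)-7,2',4'-tris(methoxymethoxy)-6,5'-diprenylisoflavan-4-one | CC(C)=CCc1cc2c(cc1OCOC)OC[C@H](c1cc(CC=C(C)C)c(OCOC)cc1OCOC)C2=O | intermediate
22 | (3S)-7,2',4'-trihydroxy-6,5'-diprenylisoflavan-4-one (CNP0166009.1) | CC(C)=CCc1cc2c(cc1O)OC[C@H](c1cc(CC=C(C)C)c(O)cc1O)C2=O | target

**Step count and risks**

Total step count: 15. Longest linear sequence: 12 steps (from 6 to 22, steps 4–15).

The three steps most likely to fail:

1. Step 12. Oxidative addition into the electron-rich, ortho-branched C8a–Br bond may be slow, and β-hydride elimination from the palladium alkoxide may reduce the C–Br bond while oxidising the primary alcohol. The fallback sets out from 18 and builds the same ring from the other side of O1. Miyaura borylation of 18 (B2pin2, Pd(dppf)Cl2, KOAc, dioxane, 90 °C) should give the aryl pinacol boronate F1. Oxidation with NaBO3·4H2O in THF/H2O at rt should give the phenol F2. Mitsunobu cyclodehydration (PPh3, DIAD, THF, 0 °C → rt) should then form the O1–C2 bond and return to the route at 19.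

2. Step 15. Acid-promoted enolisation towards C3 may erode the configuration, and cyclisation of a prenyl group onto its neighbouring phenol may compete with acetal cleavage. The fallback sets out from 21 and replaces protic solvolysis by aprotic silyl transfer. TMSOTf with 2,2'-bipyridyl in CH2Cl2 at 0 °C should convert the three aryl MOM ethers into the tris(trimethylsilyl) ether F3. This is hydrolysed by added water at neutral pH and comes back to the route at 22.

3. Step 3. The unsymmetrical allyl unit may transpose during transfer from tin, giving the 1,1-dimethylallyl isomer, and insertion at the C–Br bond may compete. The fallback sets out from 3. Stille coupling with allyltributylstannane (Pd(PPh3)4, DMF, 80 °C), which has no regiochemical ambiguity, should give 5-allyl-2-bromo-4-(methoxymethoxy)benzaldehyde F4. Cross-metathesis with 2-methylbut-2-ene (second-generation ruthenium benzylidene catalyst, CH2Cl2, 40 °C) should then return to the route at 5.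

**Further compounds**

F1 | step 12 | (2S,3R)-2-[2,4-bis(methoxymethoxy)-5-prenylphenyl]-3-[4-(methoxymethoxy)-5-prenyl-2-(4,4,5,5-tetramethyl-1,3,2-dioxaborolan-2-yl)phenyl]-3-[(triisopropylsilyl)oxy]propan-1-ol | CC(C)=CCc1cc([C@H](O[Si](C(C)C)(C(C)C)C(C)C)[C@H](CO)c2cc(CC=C(C)C)c(OCOC)cc2OCOC)c(B3OC(C)(C)C(C)(C)O3)cc1OCOC
F2 | step 12 | (2S,3R)-2-[2,4-bis(methoxymethoxy)-5-prenylphenyl]-3-[2-hydroxy-4-(methoxymethoxy)-5-prenylphenyl]-3-[(triisopropylsilyl)oxy]propan-1-ol | CC(C)=CCc1cc([C@H](O[Si](C(C)C)(C(C)C)C(C)C)[C@H](CO)c2cc(CC=C(C)C)c(OCOC)cc2OCOC)c(O)cc1OCOC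
F3 | step 15 | (3S)-6,5'-diprenyl-7,2',4'-tris[(trimethylsilyl)oxy]isoflavan-4-one | CC(C)=CCc1cc2c(cc1O[Si](C)(C)C)OC[C@H](c1cc(CC=C(C)C)c(O[Si](C)(C)C)cc1O[Si](C)(C)C)C2=O
F4 | step 3 | 5-allyl-2-bromo-4-(methoxymethoxy)benzaldehyde | C=CCc1cc(C=O)c(Br)cc1OCOC
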